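## Retrosynthetic overview

- **Feature the strategy rests on.** In labdane numbering, the six-carbon run C11–C9–C8(CH3)–C7–C6–C5 crosses ring B from the first side-chain carbon to the ring fusion. This run is C1–C6 of geraniol together with its C3 methyl, so the C8 carbinol and C9 can be fixed on the open chain by asymmetric epoxidation and anti opening at C9 by an isopropenyl copper reagent, which also brings in C10 and its methyl.
- **Side chain.** C11–C12 is cut last: a C11 phenyl sulfone carbanion plus (2E,6E)-farnesyl bromide, then reductive desulfonylation. The C3 ketone travels as a 3β-benzyl ether.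
- **Ring A.** The C4 gem-dimethyl group and 5α-H come from reductive methylation of a 4-methyl Δ4-3-ketone. That enone is cut at C1–C10 (Michael) and C4–C5 (aldol) into ethyl vinyl ketone and the ring B 2-methylcyclohexanone.
- **Ring B.** C5–C10 comes from ring-closing metathesis of the isopropenyl/prenyl diene. Hydroboration and oxidation then place the C5 ketone.
- **Order of ring formation.** Temporary C8/C11 1,3-dioxane, then ring B, then ring A.

Key step: step 7

Remark on numbering: labdane numbering is used throughout (C3 ketone, C4 gem-dimethyl, C5/C10 ring fusion, C8 carbinol, C9 side-chain carbon, C11 first chain carbon), and β is the face of the C10 methyl in the target.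

Assumption: 7–9 are drawn as the products of α-face hydroboration, 13 is left undefined at C4/C5, and 24 is a mixture at C11. None of these centres survives, and the other hydroboration adduct would lead to the same ketone 10.

## Route

Step 1
Reactants: 1 geraniol
Product: 2 (2R,3R)-2,3-epoxygeraniol
Conditions: Ti(OiPr)4 (5 mol %), D-(−)-diethyl tartrate (7 mol %), t-BuOOH (1.5 equiv, decane), 4 Å MS, CH2Cl2, −20 °C
Reagents that add atoms: tert-butyl hydroperoxide, CC(C)(C)OO
Why: Sharpless asymmetric epoxidation: the titanium tartrate complex binds the allylic hydroxyl, so only the C2–C3 alkene (later C9–C8) is oxidised while the remote prenyl alkene is left, and the D-(−)-tartrate series delivers oxygen to the face that gives the (2R,3R)-epoxide, which fixes C8 as R.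

Step 2
Reactants: 2 (2R,3R)-2,3-epoxygeraniol; 3 isopropenylmagnesium bromide
Product: 4 (2S,3R)-3,7-dimethyl-2-(prop-1-en-2-yl)oct-6-ene-1,3-diol
Conditions: 3 (3 equiv, THF), CuI (15 mol %), THF, −30 to 0 °C; aq NH4Cl
Reagents that add atoms: isopropenylmagnesium bromide 3, C=C(C)[Mg]Br
Why: Copper-catalysed SN2 opening of a 2,3-epoxy alcohol by a Grignard reagent: the nucleophile takes the secondary carbon C2 (later C9) rather than the fully substituted C3, with inversion, so the 1,3-diol results with C9 set relative to the untouched C8 (the C8 oxygen and C11 become trans-diequatorial on ring B) and with C10 and its methyl in place.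

Step 3
Reactants: 4 (2S,3R)-3,7-dimethyl-2-(prop-1-en-2-yl)oct-6-ene-1,3-diol
Product: 5 (4R,5S)-2,2,4-trimethyl-4-(4-methylpent-3-enyl)-5-(prop-1-en-2-yl)-1,3-dioxane
Conditions: Me2C(OMe)2, PPTS (5 mol %), CH2Cl2, rt
Reagents that add atoms: 2,2-dimethoxypropane, COC(C)(C)OC
Why: Acid-catalysed transacetalisation of a 1,3-diol, which touches no stereocentre, masks both hydroxyls against borane, base and lithium, and gives a dioxane chair in which the two alkenyl arms are equatorial and gauche, ready for ring closure.

Step 4
Reactants: 5 (4R,5S)-2,2,4-trimethyl-4-(4-methylpent-3-enyl)-5-(prop-1-en-2-yl)-1,3-dioxane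
Product: 6 ring B cyclohexene (4aS,8aR)-2,2,5,8a-tetramethyl-4a,7,8,8a-tetrahydro-4H-1,3-benzodioxine (C5=C10 alkene; 8β-CH3; 9α-H; trans-fused)
Conditions: second-generation Grubbs catalyst RuCl2(=CHPh)(PCy3)(H2IMes) (5 mol %), toluene (0.01 M), 80 °C, argon sparge
Reagents that add atoms: none
Why: Ring-closing metathesis to a six-membered trisubstituted cycloalkene: N-heterocyclic carbene ruthenium alkylidenes accept both 1,1-disubstituted alkenes and prenyl-type termini (as in the ring closure of linalool- and citronellene-type dienes), the loss of volatile 2-methylpropene drives the reaction, and C8 and C9 are spectators.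

Step 5
Reactants: 6 ring B cyclohexene
Product: 8 ring B alcohol (5α-OH; 10β-CH3; C8/C11 acetonide), via C5 alkylborane 7 (not isolated)
Conditions: BH3·THF, THF, 0 °C to rt; then 3 M NaOH, 30 % H2O2, 0 °C to rt
Reagents that add atoms: hydrogen peroxide, OO
Why: Hydroboration–oxidation: boron adds to the less substituted C5 and hydrogen to C10 in a syn fashion, expected from the α face opposite the axial C8 methyl, and oxidation goes with retention; the two new centres are erased (C5) or equilibrated (C10) in step 6, so the facial outcome does not matter.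

Step 6
Reactants: 8 ring B alcohol
Product: 10 ring B ketone (C5 ketone; equatorial 10α-CH3; 8β-CH3; 9α-H; C8/C11 acetonide), via 10β-methyl ketone 9 (not isolated)
Conditions: Dess–Martin periodinane, NaHCO3, CH2Cl2, 0 °C to rt; crude 9, K2CO3, MeOH, rt
Reagents that add atoms: none
Why: Dess–Martin oxidation of the secondary alcohol under buffered conditions that spare the acetal, followed by carbonate-mediated enolisation, which moves the C10 methyl out of its 1,3-diaxial contact with the C8 methyl into the equatorial α position (thermodynamic control).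

Step 7
Reactants: 10 ring B ketone; 11 ethyl vinyl ketone
Product: 14 4-methyl Δ4-octalin-3-one (10β-CH3; C8/C11 acetonide), via Michael adduct diketone 12 (not isolated), via aldol ketol 13 (not isolated)
Conditions: 11 (1.5 equiv, slow addition), NaOMe (0.3 equiv), MeOH, 0 °C to rt; then NaOMe (1.5 equiv), reflux
Reagents that add atoms: ethyl vinyl ketone 11, CCC(=O)C=C
Why: Methoxide interconverts the enolates of 10 (so the C10 configuration of 10 is irrelevant), the tetrasubstituted C5–C10 enolate adds 1,4 to 11 to form C1–C10 (12), proton transfer gives the C3–C4 enolate, this attacks the C5 carbonyl to form C4–C5 (13), and E1cB loss of water on heating gives 14. The closest known reaction is the Robinson annulation of 2,3-disubstituted 2-methylcyclohexanones with ethyl vinyl ketone, in which the new bond forms anti to the 3-substituent. Ring A closes by a favoured 6-(enolendo)-exo-trig aldol addition; the competing attack of C6 on the C3 carbonyl gives a bridged bicyclo[3.3.1] ketol that cannot dehydrate (bridgehead alkene) and returns by retro-aldol. C10 is the only new stereocentre: the trans-fused dioxane freezes the enolate half-chair with the C8 methyl axial on the β face, 1,3 to C10, and the C9–C11 arm leaning to the same face, so 11 approaches from the open α face and the C10 methyl is left β, cis to C11, just as electrophiles enter C4 of 10-methyl-3-decalone enolates anti to the angular methyl even though this is the equatorial trajectory. The step needs C10 over C6 regioselectivity, which rests on reversible enolate formation in a protic medium favouring the more substituted and more nucleophilic enolate while 11 is kept dilute by slow addition. No β-elimination can interfere because both acetal oxygens (on C8 and C11) are γ to the C5 carbonyl, and C8 and C9 are not enolisable.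

Step 8
Reactants: 14 4-methyl Δ4-octalin-3-one
Product: 16 4,4-dimethyl trans-decalin-3-one (5α-H; 10β-CH3; C8/C11 acetonide), via lithium enolate 15 (not isolated)
Conditions: Li (2.5 equiv), t-BuOH (1.0 equiv), NH3(l)–THF, −78 to −33 °C; then MeI (excess), −33 °C to rt; NH4Cl
Reagents that add atoms: iodomethane, CI
Why: Dissolving-metal reductive alkylation of an enone: two-electron reduction and axial protonation at C5 from the α face give the trans-fused C3–C4 lithium enolate 15 regiospecifically (5α-H set by the preference of the β-carbanion for the chair–chair trans geometry, anti to the C10 methyl), and C-methylation at C4 completes the gem-dimethyl group, the acetal being inert to lithium in ammonia.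

Step 9
Reactants: 16 4,4-dimethyl trans-decalin-3-one
Product: 17 3β-alcohol (C8/C11 acetonide)
Conditions: NaBH4, MeOH–CH2Cl2, 0 °C
Reagents that add atoms: none
Why: Borohydride reduction with axial hydride delivery from the α face, away from the axial 4β and 10β methyls, gives the equatorial 3β-alcohol; this centre is only a mask for the ketone, which would not survive n-BuLi in step 14 or lithium in step 15.

Step 10
Reactants: 17 3β-alcohol
Product: 18 3β-benzyl ether (C8/C11 acetonide)
Conditions: NaH, BnBr, Bu4NI (10 mol %), DMF, 0 to 40 °C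
Reagents that add atoms: benzyl bromide, BrCc1ccccc1
Why: Williamson ether synthesis under iodide catalysis; the benzyl ether is stable to the acid, phosphine, peroxide and organolithium steps ahead and leaves in the same operation as the sulfone.

Step 11
Reactants: 18 3β-benzyl ether
Product: 19 3β-benzyloxy-8α,11-diol
Conditions: AcOH–THF–H2O (3:1:1), 40 °C
Reagents that add atoms: none
Why: Mild acid-catalysed hydrolysis of the isopropylidene acetal, in which the C8–O and C11–O bonds are not broken (configuration at C8 kept) and the acidity is too low to ionise or dehydrate the tertiary carbinol.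

Step 12
Reactants: 19 3β-benzyloxy-8α,11-diol
Product: 20 11-phenyl sulfide (3β-OBn; 8α-OH)
Conditions: PhSSPh (1.5 equiv), n-Bu3P (1.5 equiv), pyridine, rt to 50 °C
Reagents that add atoms: diphenyl disulfide, c1ccccc1SSc1ccccc1
Why: Hata reaction (phosphine/disulfide, Mitsunobu-type): only the primary C11 hydroxyl forms the alkoxyphosphonium salt, which thiolate displaces by SN2, and the neutral medium avoids a C8 alkoxide and with it oxetane closure or Grob fragmentation of the 1,3-related system.

Step 13
Reactants: 20 11-phenyl sulfide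
Product: 21 11-phenyl sulfone (3β-OBn; 8α-OH)
Conditions: (NH4)6Mo7O24·4H2O (10 mol %), 30 % H2O2 (5 equiv), EtOH, 0 °C to rt
Reagents that add atoms: hydrogen peroxide, OO
Why: Molybdate-catalysed peroxide oxidation of a sulfide to the sulfone, carried out before any alkene is present, with the benzyl ether and the tertiary alcohol inert.

Step 14
Reactants: 21 11-phenyl sulfone; 22 (2E,6E)-farnesyl bromide
Product: 24 3β-benzyloxy-11-phenylsulfonylpolypoda-13E,17E,21-trien-8α-ol (C11 epimers), via dilithiated sulfone 23 (not isolated)
Conditions: n-BuLi (2.2 equiv), THF–DMPU (5:1), −78 °C; 22 (1.3 equiv), −78 to −20 °C; aq NH4Cl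
Reagents that add atoms: (2E,6E)-farnesyl bromide 22, CC(C)=CCC/C(C)=C/CC/C(C)=C/CBr
Why: Alkylation of an α-sulfonyl carbanion with an allylic bromide (Julia-type fragment coupling): the first equivalent of base takes the C8 hydroxyl proton and the second the C11 proton, the soft carbanion then displaces bromide by SN2 at the primary carbon of 22 faster than the hindered tertiary alkoxide can, the E alkenes are untouched, and the new C11 centre (mixture) is removed in step 15.

Step 15
Reactants: 24 3β-benzyloxy-11-phenylsulfonylpolypoda-13E,17E,21-trien-8α-ol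
Product: 25 polypoda-13E,17E,21-triene-3β,8α-diol
Conditions: Li (excess), t-BuOH, NH3(l)–THF, −78 °C; solid NH4Cl
Reagents that add atoms: none
Why: Dissolving-metal reduction: electron transfer cleaves the C11–S bond (reductive desulfonylation; the sulfone is homoallylic, not allylic, so the C13 alkene can neither migrate nor isomerise) and the benzylic C–O bond in one operation, while isolated trisubstituted alkenes and the tertiary alcohol are inert.

Step 16
Reactants: 25 polypoda-13E,17E,21-triene-3β,8α-diol
Product: 26 (5R,8R,9R,10S)-8-hydroxypolypoda-13E,17E,21-trien-3-one (target)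
Conditions: Dess–Martin periodinane, NaHCO3, CH2Cl2, 0 °C to rt
Reagents that add atoms: none
Why: Dess–Martin oxidation: only the secondary C3 carbinol can be oxidised, the bicarbonate buffer protects the tertiary C8 alcohol and the polyene from acid, and no stereocentre lies α to the new ketone (C4 is quaternary, C2 is a methylene).

## Compound list

1 | geraniol | CC(C)=CCC/C(C)=C/CO | starting material
2 | (2R,3R)-2,3-epoxygeraniol | CC(C)=CCC[C@@]1(C)O[C@@H]1CO | intermediate
3 | isopropenylmagnesium bromide (commercial THF solution) | C=C(C)[Mg]Br | starting material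
4 | (2S,3R)-3,7-dimethyl-2-(prop-1-en-2-yl)oct-6-ene-1,3-diol | CC(C)=CCC[C@@](C)(O)[C@H](CO)C(C)=C | intermediate
5 | (4R,5S)-2,2,4-trimethyl-4-(4-methylpent-3-enyl)-5-(prop-1-en-2-yl)-1,3-dioxane | CC1(C)OC[C@H](C(C)=C)[C@@](C)(CCC=C(C)C)O1 | intermediate
6 | ring B cyclohexene, (4aS,8aR)-2,2,5,8a-tetramethyl-4a,7,8,8a-tetrahydro-4H-1,3-benzodioxine | CC1(C)OC[C@@H]2C(C)=CCC[C@@]2(C)O1 | intermediate
7 | C5 alkylborane (5α-BH2, 10β-CH3), not isolated | CC1(C)OC[C@@H]2[C@H](C)[C@@H](B)CC[C@@]2(C)O1 | intermediate
8 | ring B alcohol (5α-OH, 10β-CH3) | CC1(C)OC[C@@H]2[C@H](C)[C@@H](O)CC[C@@]2(C)O1 | intermediate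
9 | ring B ketone with axial 10β-CH3, not isolated | CC1(C)OC[C@@H]2[C@H](C)C(=O)CC[C@@]2(C)O1 | intermediate
10 | ring B ketone with equatorial 10α-CH3, C8/C11 acetonide (key-step precursor) | CC1(C)OC[C@@H]2[C@@H](C)C(=O)CC[C@@]2(C)O1 | intermediate
11 | ethyl vinyl ketone (pent-1-en-3-one) | CCC(=O)C=C | starting material
12 | 10β-methyl-10α-(3-oxopentyl) ring B ketone (1,5-diketone), not isolated | CC1(C)OC[C@@H]2[C@@](C)(CCC(=O)CC)C(=O)CC[C@@]2(C)O1 | intermediate
13 | 5-hydroxy-4-methyldecalin-3-one ketol (C4, C5 undefined), not isolated | CC1(C)OC[C@@H]2[C@@]3(C)CCC(=O)C(C)C3(O)CC[C@@]2(C)O1 | intermediate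
14 | 4-methyl Δ4-octalin-3-one, 10β-CH3, C8/C11 acetonide (key-step product) | CC1(C)OC[C@@H]2[C@@]3(C)CCC(=O)C(C)=C3CC[C@@]2(C)O1 | intermediate
15 | lithium C3–C4 enolate, 5α-H, not isolated | CC1(C)OC[C@@H]2[C@@]3(C)CCC(O[Li])=C(C)[C@@H]3CC[C@@]2(C)O1 | intermediate
16 | 4,4-dimethyl trans-decalin-3-one, C8/C11 acetonide | CC1(C)OC[C@@H]2[C@@]3(C)CCC(=O)C(C)(C)[C@@H]3CC[C@@]2(C)O1 | intermediate
17 | 3β-alcohol, C8/C11 acetonide | CC1(C)OC[C@@H]2[C@@]3(C)CC[C@H](O)C(C)(C)[C@@H]3CC[C@@]2(C)O1 | intermediate
18 | 3β-benzyl ether, C8/C11 acetonide | CC1(C)OC[C@@H]2[C@@]3(C)CC[C@H](OCc4ccccc4)C(C)(C)[C@@H]3CC[C@@]2(C)O1 | intermediate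
19 | 3β-benzyloxy-8α,11-diol | OC[C@@H]1[C@@]2(C)CC[C@H](OCc3ccccc3)C(C)(C)[C@@H]2CC[C@@]1(C)O | intermediate
20 | 11-phenyl sulfide (3β-OBn, 8α-OH) | c1ccc(cc1)SC[C@@H]1[C@@]2(C)CC[C@H](OCc3ccccc3)C(C)(C)[C@@H]2CC[C@@]1(C)O | intermediate
21 | 11-phenyl sulfone (3β-OBn, 8α-OH) | O=S(=O)(c1ccccc1)C[C@@H]1[C@@]2(C)CC[C@H](OCc3ccccc3)C(C)(C)[C@@H]2CC[C@@]1(C)O | intermediate
22 | (2E,6E)-farnesyl bromide | CC(C)=CCC/C(C)=C/CC/C(C)=C/CBr | starting material
23 | C11,O8-dilithiated sulfone, not isolated | [Li]C(S(=O)(=O)c1ccccc1)[C@@H]1[C@@]2(C)CC[C@H](OCc3ccccc3)C(C)(C)[C@@H]2CC[C@@]1(C)O[Li] | intermediate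
24 | 3β-benzyloxy-11-phenylsulfonylpolypoda-13E,17E,21-trien-8α-ol (C11 epimers) | CC(C)=CCC/C(C)=C/CC/C(C)=C/CC(S(=O)(=O)c1ccccc1)[C@@H]1[C@@]2(C)CC[C@H](OCc3ccccc3)C(C)(C)[C@@H]2CC[C@@]1(C)O | intermediate
25 | polypoda-13E,17E,21-triene-3β,8α-diol | CC(C)=CCC/C(C)=C/CC/C(C)=C/CC[C@@H]1[C@@]2(C)CC[C@H](O)C(C)(C)[C@@H]2CC[C@@]1(C)O | intermediate
26 | (5R,8R,9R,10S)-8-hydroxypolypoda-13E,17E,21-trien-3-one, CNP0158964.2 | CC(C)=CCC/C(C)=C/CC/C(C)=C/CC[C@@H]1[C@@]2(C)CCC(=O)C(C)(C)[C@@H]2CC[C@@]1(C)O | target

## Step count and risks

Total step count: 16. Longest linear sequence: 16 steps (1 to 26). Compounds 3, 11 and 22 are bought and enter directly.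

**Risk 1: step 7.**
- What may go wrong:
  - The locked equatorial C9 arm is held close to the C10 methyl in the tetrasubstituted enolate, which may lower its share and let Michael addition leak to C6.
  - The α approach runs through a twist-boat-like transition state, which may erode the facial selectivity.
  - Enone 11 may polymerise under base.
- Fallback (from 10, back at 12 and then 14):
  - The metal enolate is replaced by a chiral secondary enamine under neutral conditions.
  - Ketone 10 is condensed with (R)-1-phenylethylamine (cat. TsOH, toluene, 4 Å MS, reflux) to the ketimine F1.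
  - Its secondary enamine tautomer adds to 11 (THF, 40 °C) through a cyclic aza-ene-type transition state. This operates only at the more substituted α-carbon, and the auxiliary should reinforce attack on the α face. The product is the adduct imine F2.
  - Buffered hydrolysis (AcOH/NaOAc, aqueous THF, rt) releases diketone 12, now isolated.
  - NaOMe in refluxing MeOH closes 12 to 14.

**Risk 2: step 4.**
- What may go wrong: neither alkene is monosubstituted, so initiation may be slow, the catalyst may decay before turnover, and intermolecular metathesis may compete.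
- Fallback (from 5, back at 6):
  - The prenyl terminus is exchanged for a vinyl group before ring closure.
  - mCPBA (1.0 equiv, NaHCO3, CH2Cl2, 0 °C) epoxidises the more electron-rich trisubstituted alkene to the terminal epoxide F3.
  - H5IO6 (THF–H2O, 0 °C, short contact) cleaves F3 to the aldehyde F4.
  - Wittig methylenation (Ph3P=CH2, THF, 0 °C) gives the vinyl/isopropenyl diene F5.
  - F5 closes with RuCl2(=CHPh)(PCy3)(H2IMes) in CH2Cl2 at 40 °C, with loss of ethene, to 6.

**Risk 3: step 14.**
- What may go wrong: the carbanion sits on a carbon that already carries the phenylsulfonyl group and hangs on C9 between two quaternary centres. C–C bond formation may therefore be slower than elimination of the bromide, O-alkylation at C8, or simple decay of 22.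
- Fallback (from 19, back at 25):
  - The stabilised carbanion is replaced by an unstabilised, sterically slimmer C11 organometallic, and no desulfonylation is needed.
  - Diol 19 is converted with I2, PPh3 and imidazole (CH2Cl2, 0 °C) into the primary 11-iodide F6.
  - t-BuLi (3.2 equiv, Et2O–pentane, −78 °C) removes the hydroxyl proton and effects iodine–lithium exchange to the dilithio species F7.
  - MgBr2·OEt2 turns F7 into the bis(bromomagnesium) species F8.
  - F8 is coupled with 22 under Li2CuCl4 catalysis (THF, −78 to 0 °C), with attack at the unsubstituted allylic terminus and retention of the E geometry, to the 3β-benzyl ether F9.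
  - Lithium in ammonia as in step 15 removes the benzyl group and gives 25.

## Further compounds

F1 | step 7 | (R)-1-phenylethylamine ketimine of 10 | C[C@@H](N=C1CC[C@@]2(C)OC(C)(C)OC[C@@H]2[C@H]1C)c1ccccc1
F2 | step 7 | (R)-1-phenylethylamine ketimine of 12 | C[C@@H](N=C1CC[C@@]2(C)OC(C)(C)OC[C@@H]2[C@@]1(C)CCC(=O)CC)c1ccccc1
F3 | step 4 | terminal (prenyl) epoxide of 5, epoxide carbon undefined | CC1(C)OC[C@H](C(C)=C)[C@@](C)(CCC2OC2(C)C)O1
F4 | step 4 | 3-[(4R,5S)-2,2,4-trimethyl-5-(prop-1-en-2-yl)-1,3-dioxan-4-yl]propanal | CC1(C)OC[C@H](C(C)=C)[C@@](C)(CCC=O)O1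
F5 | step 4 | (4R,5S)-4-(but-3-enyl)-2,2,4-trimethyl-5-(prop-1-en-2-yl)-1,3-dioxane | CC1(C)OC[C@H](C(C)=C)[C@@](C)(CCC=C)O1
F6 | step 14 | 11-iodide (3β-OBn, 8α-OH) | IC[C@@H]1[C@@]2(C)CC[C@H](OCc3ccccc3)C(C)(C)[C@@H]2CC[C@@]1(C)O
F7 | step 14 | C11,O8-dilithio species | [Li]C[C@@H]1[C@@]2(C)CC[C@H](OCc3ccccc3)C(C)(C)[C@@H]2CC[C@@]1(C)O[Li]
F8 | step 14 | C11,O8-bis(bromomagnesium) species | Br[Mg]C[C@@H]1[C@@]2(C)CC[C@H](OCc3ccccc3)C(C)(C)[C@@H]2CC[C@@]1(C)O[Mg]Br
F9 | step 14 | 3β-benzyloxypolypoda-13E,17E,21-trien-8α-ol | CC(C)=CCC/C(C)=C/CC/C(C)=C/CC[C@@H]1[C@@]2(C)CC[C@H](OCc3ccccc3)C(C)(C)[C@@H]2CC[C@@]1(C)O
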